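Compound numbers below are those of the steps and of the compound list.

## Analysis of the target

Target 26 is a biflavonoid. C3 of a naringenin-type flavanone (5,7-dihydroxy, 4-hydroxyphenyl at C2) is bonded to C3' of ring B of a 5-hydroxy-7-methoxyflavone that carries a hydroxyl group at C4'. The only stereocentres are the neighbouring flavanone carbons C2 (S) and C3 (R). They are trans, with both aryl groups equatorial on ring C; C3 lies between the C4 ketone and an aryl ring and equilibrates easily, so trans is the thermodynamic arrangement and only C2 needs absolute control. C2 is fragile: under base the C3 enolate can expel the C8a phenoxide (retro-oxa-Michael), and reclosure of the chalcone erases the configuration, so everything after ring closure must be acidic, neutral or only weakly basic. Further demands are five free phenols beside one methyl ether (flavone C7, to be told apart from the flavone C5 hydroxyl), two differently substituted phloroglucinol rings, and a crowded C3–C3' bond between a tertiary sp3 carbon and an aryl carbon ortho to oxygen. The strategy rests on the benzo ring of the flavone: O1 sits on C8a, the C4 carbonyl on the adjacent C4a, and oxygens on C5 and C7. That is the pattern 3,5-dimethoxybenzyne 23 acquires when its two aryne carbons take up the hydroxyl oxygen and the acyl group of a carboxylic acid. With the arylpropiolic acid 22 the resulting phenoxide closes on the triple bond, so the flavone can be built last on a finished flavanone whose C3–C3' bond has been present from the first step.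

## Retrosynthetic reasoning

**26 to 25.** Only protecting-group C–O bonds are cut: four benzyl ethers and the methyl ether at flavone C5. Benzyl and methyl are chosen so that one boron Lewis acid removes every benzyl group and, through chelation to the flavone C4 carbonyl, only the peri methyl group; the C7 methoxy group of 26 is then never handled separately. The forward step must stay acidic so that C2 is not touched.

**25 to 22 and 8.** The flavone is cut at O1–C8a, C4–C4a and O1–C2. This removes its whole pyranone ring and leaves the carboxyl group of 22 and aryne 23, generated from 8. The cut is made here because all three bonds form in one operation, the regiochemistry is dictated by the methoxy group next to the aryne, and the ring A carbons of the flavone arrive as a symmetrical three-step building block. Classical flavone syntheses would instead need strong base or strong acid on the flavanone. The forward reaction has to generate 23 with fluoride, add the carboxylate oxygen, shift the acyl group to carbon, close ynone 24 in the 6-endo mode, and leave C2 alone.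

**22 to 20.** The carboxylic acid is traced to a primary propargylic alcohol. Attaching an alkynoic acid directly to an aryl bromide at the flavanone stage would need an amidine or fluoride base in a dipolar solvent, which are the conditions under which C2 is lost. The alcohol can be introduced before any stereocentre exists and is raised to the acid under mildly acidic oxidation.

**20 to 19.** The flavanone O1–C2 bond is cut (oxa-Michael). This is the bond that forms most easily, and the open form 19 is achiral, so a chiral catalyst can decide C2 at the moment of closure; C3 follows by equilibration to trans.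

**19 to 18.** The free phenol is traced to a benzyl ether. With all three ring A oxygens benzylated, the chalcone cannot close by itself; chelation between the ketone and an ortho ether oxygen allows one benzyl group to be removed selectively when closure is wanted.

**18 to 16 and 17.** The C2=C3 double bond is cut (Knoevenagel condensation), which brings in C2 and its aryl group as aldehyde 17.

**16 to 14 and 15.** The aryl–alkyne bond is cut (Sonogashira coupling), placed at the achiral deoxybenzoin stage where amine base is harmless.

**14 to 11 and 12, and 11 to 9.** The C4–C4a bond is cut (Friedel–Crafts acylation of the symmetrical arene 12). The crowded C3–C3' bond of 26 is thereby recognised as the ordinary CH2–aryl bond of the arylacetic acid 9, whose phenol only needs benzylation.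

**8 to 6 to 2 to 1.** The silyl group and the triflate are removed in turn; the silyl group is placed by carbamate-directed ortho-metalation of the derivative 2 of phenol 1.

## Alternatives that were turned down

**Alternative 1:** The flavanone C2–aryl bond and the C3–C3' bond are cut together. The pieces are 5,7-bis(benzyloxy)chromone A2, 4-(benzyloxy)phenylzinc chloride A3 and the bromoflavone A4 (5-benzyloxy-2-[4-(benzyloxy)-3-bromophenyl]-7-methoxychromen-4-one). Forward, [RhCl(C2H4)2]2 with one enantiomer of BINAP would add A3 to C2 of A2 in the presence of chlorotrimethylsilane. The enol silane A5 so formed would be arylated at C3 by A4 with Pd(dba)2, P(t-Bu)3 and ZnF2 to give the pentabenzyl ether A1.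

- For: high convergence; C2 is set by a catalytic asymmetric conjugate addition of a type established for chromones; the aryl group enters C3 anti to the C2 substituent; no open chalcone is ever handled.
- Against: the C3–C3' bond would be formed between an enolate carbon flanked by the C2 aryl group and an aryl bromide with an ortho benzyloxy group, the most hindered bond of the molecule. Under the fluoride conditions of that coupling a zinc or palladium enolate of a flavanone can eject the C8a phenoxide, which is the same loss of C2 that threatens the chosen route. A2 is an electron-rich 5-alkoxychromone and a sluggish acceptor. A4 still needs its own regiodefined flavone synthesis with C5 and C7 differentiated by separate protecting groups.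
- Comparison: on absolute control at C2 this alternative is stronger than step 9 of the chosen route, and its longest linear sequence is shorter. The chosen route offers in exchange a C3–C3' bond that never has to be made at the crowded stage, and a C5/C7 differentiation that comes from a symmetrical aryne and one chelation-controlled demethylation.

**Alternative 2:** Ring C of the flavanone is cut at C3–C4 and O1–C2 after the C4 carbonyl has been taken back to a methoxy-bearing carbon. The pieces are the salicylaldehyde A7 (2,4-bis(benzyloxy)-6-hydroxybenzaldehyde) and the (E)-stilbene A8, which already carries the flavone. A chiral BINOL-derived N-triflyl phosphoramide with trimethyl orthoformate would convert A7 into the O-methyl oxocarbenium (methoxy ortho-quinone methide cation) A9. This would add across A8 to give the 2,3-trans-4-methoxyflavan A6.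

- For: the trans relation comes stereospecifically from the alkene geometry, not from equilibration; no base is involved; ring C and both stereocentres form in one step.
- Against: a 1,2-diaryl alkene is a much weaker 2π partner than a styrene, and the aryl group on the C3 side of A8 carries an acyloxy group and an electron-poor flavone, which lowers its nucleophilicity further. The basic flavone carbonyl competes for the acid catalyst. C4 enters at the wrong oxidation level, so ether cleavage, oxidation and pivalate removal must follow. The flavone and the stilbene must both be built before the key step.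
- Comparison: on trans control, and on keeping the base-labile flavanone out of the route until late, this alternative is stronger. The chosen route offers C4 at the correct oxidation level from the acylation onward and a flavone that is made in a single late operation.

**Alternative 3:** The C2–C3 bond is cut. C3 is traced to a carbene and C2 to the benzylic C–H bond of an ortho 4-(benzyloxy)benzyl ether in the α-diazo deoxybenzoin A11. Dirhodium tetrakis(N-phthaloyl-tert-leucinate), Rh2(PTTL)4 (the enantiomer that gives the 2S product), would release dinitrogen, and the rhodium-bound carbene would insert into that C–H bond to close ring C as A10.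

- For: the medium is neutral, so the ring cannot reopen; the C–H bond is strongly activated by the ether oxygen and the para-alkoxyaryl group; C2 is formed under catalyst control.
- Against: the insertion must close a six-membered ring, whereas this catalyst class is best established for five-membered closure. The ether oxygen can instead attack the carbene and give ylide-derived rearrangement products. Ring A needs three 4-(benzyloxy)benzyl ethers to stay symmetrical, and a silyl ether is needed on the flavone, so the protecting-group load and the number of deprotection steps are high. Diazo transfer is required on a hindered deoxybenzoin that already carries the flavone.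
- Comparison: on neutrality during ring closure this alternative is stronger. The chosen route offers a plain benzyl/methyl protecting scheme removed in one step, no diazo compound, and a flavone built after, not before, the stereocentres.

Key step: step 11

## Route

Remark on assumptions: 1,3,5-tris(benzyloxy)benzene 12 is taken to be commercially available, and the sense of induction in step 9 is assigned by analogy, the pseudoenantiomeric catalyst serving if it proves reversed.

Step 1
Reactants: 1 3,5-dimethoxyphenol
Product: 2 3,5-dimethoxyphenyl N-isopropylcarbamate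
Conditions: i-PrNCO, Et3N (cat.), CH2Cl2, rt
Reagents that add atoms: isopropyl isocyanate, CC(C)N=C=O
Why: Base-catalysed addition of the phenol to the isocyanate installs the strongest oxygen-based director for ortho-metalation; the phenol has only one hydroxyl, so there is no selectivity issue.

Step 2
Reactants: 2 3,5-dimethoxyphenyl N-isopropylcarbamate
Product: 6 3,5-dimethoxy-2-(trimethylsilyl)phenyl N-isopropylcarbamate, via N-silyl carbamate 3 (not isolated), via aryllithium 4 (not isolated), via bis-silyl carbamate 5 (not isolated)
Conditions: TBSOTf, TMEDA, Et2O, 0 °C to rt; n-BuLi, TMEDA, −78 °C; TMSCl, −78 °C to rt; aq. NaHSO4, 0 °C (brief)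
Reagents that add atoms: chlorotrimethylsilane, C[Si](C)(C)Cl
Why: Directed ortho-metalation: the N–H is masked in the flask as the N-silyl carbamate, n-BuLi/TMEDA lithiates the position flanked by the carbamate and a methoxy group (the carbamate outranks methoxy as a director, so this site is preferred over the one between the two methoxy groups), silyl chloride quenches the aryllithium, and cold aqueous acid removes the N-silyl group only.

Step 3
Reactants: 6 3,5-dimethoxy-2-(trimethylsilyl)phenyl N-isopropylcarbamate
Product: 8 3,5-dimethoxy-2-(trimethylsilyl)phenyl trifluoromethanesulfonate, via silylphenol 7 (not isolated)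
Conditions: DBU, Et2NH, MeCN, 40 °C; then PhNTf2, rt
Reagents that add atoms: N-phenylbis(trifluoromethanesulfonimide), O=S(=O)(N(c1ccccc1)S(=O)(=O)C(F)(F)F)C(F)(F)F
Why: The N-monosubstituted carbamate is cleaved by DBU-induced E1cB elimination, the released isocyanate being scavenged by diethylamine; this frees the phenoxide without acid, which the electron-rich aryl–silicon bond would not survive, and triflation in the same flask gives the ortho-silylaryl triflate.

Step 4
Reactants: 9 2-(5-bromo-2-hydroxyphenyl)acetic acid
Product: 11 2-[2-(benzyloxy)-5-bromophenyl]acetic acid, via benzyl ester 10 (not isolated)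
Conditions: BnBr, K2CO3, DMF, 60 °C; then NaOH, MeOH/H2O, 60 °C; aq. HCl
Reagents that add atoms: benzyl bromide, BrCc1ccccc1
Why: Williamson O-benzylation of phenoxide and carboxylate, then saponification of the benzyl ester, to which the aryl benzyl ether is inert; the phenol must be masked because 2-hydroxybenzyl ketones cyclodehydrate to benzofurans.

Step 5
Reactants: 11 2-[2-(benzyloxy)-5-bromophenyl]acetic acid; 12 1,3,5-tris(benzyloxy)benzene
Product: 14 2-[2-(benzyloxy)-5-bromophenyl]-1-[2,4,6-tris(benzyloxy)phenyl]ethan-1-one, via mixed anhydride 13 (not isolated)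
Conditions: (CF3CO)2O, CH2Cl2, 0 °C to rt
Reagents that add atoms: none
Why: Friedel–Crafts acylation through the mixed trifluoroacetic anhydride; the threefold-activated arene 12 reacts without an added Lewis acid at any of its three equivalent positions, the ketone formed deactivates the ring against a second acylation, and benzyl ethers tolerate the mild acid.

Step 6
Reactants: 14 2-[2-(benzyloxy)-5-bromophenyl]-1-[2,4,6-tris(benzyloxy)phenyl]ethan-1-one; 15 prop-2-yn-1-ol
Product: 16 2-[2-(benzyloxy)-5-(3-hydroxyprop-1-yn-1-yl)phenyl]-1-[2,4,6-tris(benzyloxy)phenyl]ethan-1-one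
Conditions: Pd(PPh3)2Cl2 (5 mol%), CuI (5 mol%), Et3N, DMF, 80 °C
Reagents that add atoms: none
Why: Sonogashira coupling of the aryl bromide with the terminal alkyne; it is run before any stereocentre exists, so the amine base can do no harm, and the propargylic alcohol serves as a latent carboxylic acid.

Step 7
Reactants: 16 2-[2-(benzyloxy)-5-(3-hydroxyprop-1-yn-1-yl)phenyl]-1-[2,4,6-tris(benzyloxy)phenyl]ethan-1-one; 17 4-(benzyloxy)benzaldehyde
Product: 18 (E)-2-[2-(benzyloxy)-5-(3-hydroxyprop-1-yn-1-yl)phenyl]-3-[4-(benzyloxy)phenyl]-1-[2,4,6-tris(benzyloxy)phenyl]prop-2-en-1-one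
Conditions: piperidine (0.3 equiv), AcOH (0.3 equiv), toluene, reflux, Dean–Stark
Reagents that add atoms: none
Why: Knoevenagel condensation of the methylene group flanked by the ketone and an aryl ring with the aldehyde, driven by azeotropic removal of water; with all three ring A oxygens benzylated no oxa-Michael closure can follow, so the open chalcone should be isolated, the E isomer (aroyl trans to the β-aryl group) being expected.

Step 8
Reactants: 18 (E)-2-[2-(benzyloxy)-5-(3-hydroxyprop-1-yn-1-yl)phenyl]-3-[4-(benzyloxy)phenyl]-1-[2,4,6-tris(benzyloxy)phenyl]prop-2-en-1-one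
Product: 19 (E)-1-[2,4-bis(benzyloxy)-6-hydroxyphenyl]-2-[2-(benzyloxy)-5-(3-hydroxyprop-1-yn-1-yl)phenyl]-3-[4-(benzyloxy)phenyl]prop-2-en-1-one
Conditions: BCl3 (2.2 equiv), CH2Cl2, −78 °C; MeOH, then pH 7 phosphate buffer, cold
Reagents that add atoms: none
Why: Chelation-controlled ether cleavage: boron held between the ketone oxygen and an ortho ether oxygen cleaves that benzyl ether at −78 °C while the unactivated benzyl ethers remain; one equivalent is taken up by the propargylic hydroxyl and released on methanolysis, and the boron chelate keeps the phenoxide away from the enone β-carbon until the cold neutral quench.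

Step 9
Reactants: 19 (E)-1-[2,4-bis(benzyloxy)-6-hydroxyphenyl]-2-[2-(benzyloxy)-5-(3-hydroxyprop-1-yn-1-yl)phenyl]-3-[4-(benzyloxy)phenyl]prop-2-en-1-one
Product: 20 (2S,3R)-5,7-bis(benzyloxy)-3-[2-(benzyloxy)-5-(3-hydroxyprop-1-yn-1-yl)phenyl]-2-[4-(benzyloxy)phenyl]chroman-4-one
Conditions: thiourea from 9-amino-9-deoxy-epi-quinidine and 3,5-bis(trifluoromethyl)phenyl isothiocyanate (10 mol%), toluene, −20 to 0 °C
Reagents that add atoms: none
Why: Proposed new method: the quinuclidine nitrogen of the catalyst deprotonates the ketone-chelated phenol while the thiourea hydrogen-bonds to the enone carbonyl, so the phenoxide is delivered within a chiral ion pair to one face of the β-carbon (6-endo-trig oxa-Michael addition, which sets C2; 2S is expected with the quinidine-derived catalyst); protonation of the enol and amine-mediated equilibration at C3 should give the diequatorial 2,3-trans isomer; the closest known reaction type is the cinchona-thiourea-catalysed oxa-Michael cyclisation of 2'-hydroxychalcones bearing an α-alkoxycarbonyl group, and α-aryl chalcones have not been shown in it.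

Step 10
Reactants: 20 (2S,3R)-5,7-bis(benzyloxy)-3-[2-(benzyloxy)-5-(3-hydroxyprop-1-yn-1-yl)phenyl]-2-[4-(benzyloxy)phenyl]chroman-4-one
Product: 22 3-{4-(benzyloxy)-3-[(2S,3R)-5,7-bis(benzyloxy)-2-[4-(benzyloxy)phenyl]-4-oxochroman-3-yl]phenyl}prop-2-ynoic acid, via ynal 21 (not isolated)
Conditions: TEMPO (0.2 equiv), PhI(OAc)2 (2.5 equiv), CH2Cl2/MeCN/H2O, rt
Reagents that add atoms: water, O
Why: Nitroxyl-catalysed oxidation with PhI(OAc)2 as terminal oxidant takes the primary propargylic alcohol to the ynal and, through its hydrate, on to the ynoic acid in a mildly acidic medium, so the base-labile C2 and C3 centres are not disturbed; benzyl ethers and the ketone are inert.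

Step 11
Reactants: 22 3-{4-(benzyloxy)-3-[(2S,3R)-5,7-bis(benzyloxy)-2-[4-(benzyloxy)phenyl]-4-oxochroman-3-yl]phenyl}prop-2-ynoic acid; 8 3,5-dimethoxy-2-(trimethylsilyl)phenyl trifluoromethanesulfonate
Product: 25 2-{4-(benzyloxy)-3-[(2S,3R)-5,7-bis(benzyloxy)-2-[4-(benzyloxy)phenyl]-4-oxochroman-3-yl]phenyl}-5,7-dimethoxy-4H-chromen-4-one, via 3,5-dimethoxybenzyne 23 (not isolated), via ortho-hydroxyaryl ynone 24 (not isolated)
Conditions: 8 (1.5 equiv), CsF (4 equiv), THF, 125 °C, sealed tube
Reagents that add atoms: none
Why: Fluoride attacks the silicon of 8 and loss of triflate gives aryne 23; the cesium carboxylate of 22 adds through oxygen to the aryne carbon remote from the flanking methoxy group, because attack there places the developing negative charge on the carbon next to the inductively withdrawing C–OMe bond (O1–C8a). The aryl anion, now held between the ester oxygen and that methoxy group, attacks its own ester carbonyl through a four-membered transition state, and the acyl group moves from oxygen to carbon (C4–C4a) to give the phenoxide of ynone 24. The phenoxide adds to the β-carbon of the ynone in a 6-endo-dig oxa-Michael closure (O1–C2), and protonation at C3 completes the pyranone ring of the flavone. The closest known reaction type is the fluoride-induced insertion of arynes into the C–O bond of carboxylic acids to give ortho-hydroxyaryl ketones, which with arylpropiolic acids runs on to flavones under these conditions. No stereocentre is formed; C2 and C3 of the flavanone must pass through unchanged, which is helped by the absence of a free phenol in 22, by the low solubility of CsF in THF and by the acid proton that buffers the fluoride, while C3 returns to trans in any case. The step needs regioselective aryne addition (secured by the methoxy group next to the triple bond, the second methoxy group being too remote to matter), acyl transfer ahead of protonation of the aryl anion (aprotic THF and heat), and 6-endo over 5-exo closure (the β-carbon is the conjugate position of the ynone and carries the aryl group).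

Step 12
Reactants: 25 2-{4-(benzyloxy)-3-[(2S,3R)-5,7-bis(benzyloxy)-2-[4-(benzyloxy)phenyl]-4-oxochroman-3-yl]phenyl}-5,7-dimethoxy-4H-chromen-4-one
Product: 26 5-hydroxy-2-{4-hydroxy-3-[(2S,3R)-5,7-dihydroxy-2-(4-hydroxyphenyl)-4-oxochroman-3-yl]phenyl}-7-methoxy-4H-chromen-4-one
Conditions: BCl3 (excess), C6HMe5, CH2Cl2, −78 to 0 °C; MeOH
Reagents that add atoms: none
Why: BCl3 cleaves the four aryl benzyl ethers at low temperature, with pentamethylbenzene trapping the benzyl cations so that the phloroglucinol-type rings are not C-benzylated; on warming, boron chelated between the flavone C4 carbonyl and the peri C5 methoxy oxygen removes that methyl group only, the unchelated C7 methoxy group remaining, and the acidic medium does not open the flavanone through its enolate.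

## Compound list

1 | 3,5-dimethoxyphenol | COc1cc(O)cc(OC)c1 | starting material
2 | 3,5-dimethoxyphenyl N-isopropylcarbamate | COc1cc(OC)cc(OC(=O)NC(C)C)c1 | intermediate
3 | 3,5-dimethoxyphenyl N-(tert-butyldimethylsilyl)-N-isopropylcarbamate (formed in the flask) | COc1cc(OC)cc(OC(=O)N(C(C)C)[Si](C)(C)C(C)(C)C)c1 | intermediate
4 | 2-lithio-3,5-dimethoxyphenyl N-(tert-butyldimethylsilyl)-N-isopropylcarbamate (formed in the flask) | COc1cc(OC)c([Li])c(OC(=O)N(C(C)C)[Si](C)(C)C(C)(C)C)c1 | intermediate
5 | 3,5-dimethoxy-2-(trimethylsilyl)phenyl N-(tert-butyldimethylsilyl)-N-isopropylcarbamate (formed in the flask) | COc1cc(OC)c([Si](C)(C)C)c(OC(=O)N(C(C)C)[Si](C)(C)C(C)(C)C)c1 | intermediate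
6 | 3,5-dimethoxy-2-(trimethylsilyl)phenyl N-isopropylcarbamate | COc1cc(OC)c([Si](C)(C)C)c(OC(=O)NC(C)C)c1 | intermediate
7 | 3,5-dimethoxy-2-(trimethylsilyl)phenol (formed in the flask) | COc1cc(OC)c([Si](C)(C)C)c(O)c1 | intermediate
8 | 3,5-dimethoxy-2-(trimethylsilyl)phenyl trifluoromethanesulfonate | COc1cc(OC)c([Si](C)(C)C)c(OS(=O)(=O)C(F)(F)F)c1 | intermediate
9 | 2-(5-bromo-2-hydroxyphenyl)acetic acid | OC(=O)Cc1cc(Br)ccc1O | starting material
10 | benzyl 2-[2-(benzyloxy)-5-bromophenyl]acetate (formed in the flask) | O=C(Cc1cc(Br)ccc1OCc1ccccc1)OCc1ccccc1 | intermediate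
11 | 2-[2-(benzyloxy)-5-bromophenyl]acetic acid | OC(=O)Cc1cc(Br)ccc1OCc1ccccc1 | intermediate
12 | 1,3,5-tris(benzyloxy)benzene | c1ccc(COc2cc(OCc3ccccc3)cc(OCc3ccccc3)c2)cc1 | starting material
13 | 2-[2-(benzyloxy)-5-bromophenyl]acetic trifluoroacetic anhydride (formed in the flask) | O=C(Cc1cc(Br)ccc1OCc1ccccc1)OC(=O)C(F)(F)F | intermediate
14 | 2-[2-(benzyloxy)-5-bromophenyl]-1-[2,4,6-tris(benzyloxy)phenyl]ethan-1-one | O=C(Cc1cc(Br)ccc1OCc1ccccc1)c1c(OCc2ccccc2)cc(OCc2ccccc2)cc1OCc1ccccc1 | intermediate
15 | prop-2-yn-1-ol | OCC#C | starting material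
16 | 2-[2-(benzyloxy)-5-(3-hydroxyprop-1-yn-1-yl)phenyl]-1-[2,4,6-tris(benzyloxy)phenyl]ethan-1-one | O=C(Cc1cc(C#CCO)ccc1OCc1ccccc1)c1c(OCc2ccccc2)cc(OCc2ccccc2)cc1OCc1ccccc1 | intermediate
17 | 4-(benzyloxy)benzaldehyde | O=Cc1ccc(OCc2ccccc2)cc1 | starting material
18 | (E)-2-[2-(benzyloxy)-5-(3-hydroxyprop-1-yn-1-yl)phenyl]-3-[4-(benzyloxy)phenyl]-1-[2,4,6-tris(benzyloxy)phenyl]prop-2-en-1-one | O=C(c1c(OCc2ccccc2)cc(OCc2ccccc2)cc1OCc1ccccc1)/C(=C/c1ccc(OCc2ccccc2)cc1)c1cc(C#CCO)ccc1OCc1ccccc1 | intermediate
19 | (E)-1-[2,4-bis(benzyloxy)-6-hydroxyphenyl]-2-[2-(benzyloxy)-5-(3-hydroxyprop-1-yn-1-yl)phenyl]-3-[4-(benzyloxy)phenyl]prop-2-en-1-one | O=C(c1c(O)cc(OCc2ccccc2)cc1OCc1ccccc1)/C(=C/c1ccc(OCc2ccccc2)cc1)c1cc(C#CCO)ccc1OCc1ccccc1 | intermediate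
20 | (2S,3R)-5,7-bis(benzyloxy)-3-[2-(benzyloxy)-5-(3-hydroxyprop-1-yn-1-yl)phenyl]-2-[4-(benzyloxy)phenyl]chroman-4-one | OCC#Cc3ccc(OCc6ccccc6)c([C@H]4C(=O)c5c(OCc6ccccc6)cc(OCc6ccccc6)cc5O[C@@H]4c4ccc(OCc6ccccc6)cc4)c3 | intermediate
21 | 3-{4-(benzyloxy)-3-[(2S,3R)-5,7-bis(benzyloxy)-2-[4-(benzyloxy)phenyl]-4-oxochroman-3-yl]phenyl}prop-2-ynal (formed in the flask) | O=CC#Cc3ccc(OCc6ccccc6)c([C@H]4C(=O)c5c(OCc6ccccc6)cc(OCc6ccccc6)cc5O[C@@H]4c4ccc(OCc6ccccc6)cc4)c3 | intermediate
22 | 3-{4-(benzyloxy)-3-[(2S,3R)-5,7-bis(benzyloxy)-2-[4-(benzyloxy)phenyl]-4-oxochroman-3-yl]phenyl}prop-2-ynoic acid | OC(=O)C#Cc3ccc(OCc6ccccc6)c([C@H]4C(=O)c5c(OCc6ccccc6)cc(OCc6ccccc6)cc5O[C@@H]4c4ccc(OCc6ccccc6)cc4)c3 | intermediate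
23 | 3,5-dimethoxybenzyne (1,2-didehydro-3,5-dimethoxybenzene; formed in the flask) | COC1=CC(OC)=CC#C1 | intermediate
24 | (2S,3R)-5,7-bis(benzyloxy)-3-{2-(benzyloxy)-5-[3-(2-hydroxy-4,6-dimethoxyphenyl)-3-oxoprop-1-yn-1-yl]phenyl}-2-[4-(benzyloxy)phenyl]chroman-4-one (formed in the flask) | COc1cc(O)c(C(=O)C#Cc3ccc(OCc6ccccc6)c([C@H]4C(=O)c5c(OCc6ccccc6)cc(OCc6ccccc6)cc5O[C@@H]4c4ccc(OCc6ccccc6)cc4)c3)c(OC)c1 | intermediate
25 | 2-{4-(benzyloxy)-3-[(2S,3R)-5,7-bis(benzyloxy)-2-[4-(benzyloxy)phenyl]-4-oxochroman-3-yl]phenyl}-5,7-dimethoxy-4H-chromen-4-one | COc1cc(OC)c2c(=O)cc(-c3ccc(OCc6ccccc6)c([C@H]4C(=O)c5c(OCc6ccccc6)cc(OCc6ccccc6)cc5O[C@@H]4c4ccc(OCc6ccccc6)cc4)c3)oc2c1 | intermediate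
26 | 5-hydroxy-2-{4-hydroxy-3-[(2S,3R)-5,7-dihydroxy-2-(4-hydroxyphenyl)-4-oxochroman-3-yl]phenyl}-7-methoxy-4H-chromen-4-one | COc1cc(O)c2c(=O)cc(-c3ccc(O)c([C@H]4C(=O)c5c(O)cc(O)cc5O[C@@H]4c4ccc(O)cc4)c3)oc2c1 | target

## Step count and least certain steps

Total step count: 12. Longest linear sequence: 9 steps (steps 4 to 12, from acid 9); the aryne precursor 8 is a three-step side branch (steps 1 to 3).

**Step 9 (proposed new method).** The most likely failure is poor enantioselection.
- Closure of 19 without the catalyst, on silica or with traces of base, can compete with the catalysed path.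
- The amine of the catalyst can reopen the product, so the enantiomeric purity may drift downward with time.
- The α-aryl group twists the enone and gives the thiourea a weaker hold than the β-keto ester substrates for which this catalysis is established.
- The E/Z purity of 19 may also matter.

Fallback by known chemistry, from 19 back to 20: 19 is closed with NaOAc in refluxing ethanol to the racemic trans-flavanone, a 1:1 mixture of 20 and its enantiomer, (2R,3S)-5,7-bis(benzyloxy)-3-[2-(benzyloxy)-5-(3-hydroxyprop-1-yn-1-yl)phenyl]-2-[4-(benzyloxy)phenyl]chroman-4-one F1. The two are separated by preparative chromatography on an amylose tris(3,5-dimethylphenylcarbamate) stationary phase. F1 is returned to the racemate with DBU in THF (ring opening to the phenoxide of 19 and reclosure) and recycled, and the route continues from 20.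

**Step 11 (key step).** The most likely failure is loss of configuration at C2.
- At 125 °C fluoride, or the phenoxide of 24, may deprotonate C3; the enolate then expels the C8a phenoxide and the ring recloses without selectivity.
- The aryl anion may be protonated before acyl transfer, which stops the sequence at the aryl ester.
- The cesium propiolate may decarboxylate.
- Ynone 24 may close in the 5-exo mode.

Fallback, from 18 back to 25, runs the aryne step before any stereocentre exists. Compound 18 is oxidised with TEMPO and PhI(OAc)2 through the chalcone ynal F2 to the chalcone propiolic acid F3. F3 is treated with 8 and CsF in THF at 125 °C, where nothing can epimerise and no free phenol is present. This passes through 23 and the chalcone-bearing ortho-hydroxyaryl ynone F4 to the chalcone–dimethoxyflavone F5. BCl3 at −78 °C, with one extra equivalent for the flavone carbonyl, removes one ortho benzyl ether of the chalcone to give the 2'-hydroxychalcone–flavone F6; the flavone C5 methyl ether is not cleaved at this temperature. Closure of F6 with the catalyst of step 9 then gives 25.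

**Step 8.** The most likely failures are:
- premature, uncontrolled ring closure of the freed 2'-hydroxychalcone during quench or chromatography, which would carry racemic 20 into step 9;
- conversion of the propargylic hydroxyl into the chloride through its dichloroborinate;
- cleavage of further benzyl ethers by the extra equivalent of BCl3.

Fallback, from 14 back to 20, moves the debenzylation to a stage with neither an enone nor a propargylic alcohol. Compound 14 with BCl3 (1.1 equiv) at −78 °C gives 1-[2,4-bis(benzyloxy)-6-hydroxyphenyl]-2-[2-(benzyloxy)-5-bromophenyl]ethan-1-one F7. Sonogashira coupling with 15 gives the hydroxy alkynol deoxybenzoin F8. F8, aldehyde 17 and piperidine in refluxing ethanol give, by tandem Knoevenagel condensation and oxa-Michael closure, the racemic trans-flavanone (20 with its enantiomer F1). This is resolved and recycled as in the fallback to step 9.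

**Step 12.** The most likely failures are:
- Friedel–Crafts C-benzylation of the freed phloroglucinol ring if the scavenger is outrun;
- incomplete demethylation at C5 at low temperature, or loss of the C7 methyl group on long warming;
- Lewis-acid ionisation of the benzylic C2–O1 bond, which would epimerise C2.

Fallback, from 25 to 26, separates the two tasks. Hydrogenolysis with H2 over palladium on carbon in THF/MeOH removes the four benzyl ethers and gives the 5,7-dimethoxyflavone tetraphenol F9. BCl3 in CH2Cl2 at 0 °C is then used only for the chelation-controlled demethylation at C5 and gives 26.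

## Further compounds

F1 | step 9 | (2R,3S)-5,7-bis(benzyloxy)-3-[2-(benzyloxy)-5-(3-hydroxyprop-1-yn-1-yl)phenyl]-2-[4-(benzyloxy)phenyl]chroman-4-one (enantiomer of 20) | OCC#Cc3ccc(OCc6ccccc6)c([C@@H]4C(=O)c5c(OCc6ccccc6)cc(OCc6ccccc6)cc5O[C@H]4c4ccc(OCc6ccccc6)cc4)c3
F2 | step 11 | (E)-3-{4-(benzyloxy)-3-[1-(4-(benzyloxy)phenyl)-3-oxo-3-(2,4,6-tris(benzyloxy)phenyl)prop-1-en-2-yl]phenyl}prop-2-ynal | O=C(c1c(OCc2ccccc2)cc(OCc2ccccc2)cc1OCc1ccccc1)/C(=C/c1ccc(OCc2ccccc2)cc1)c1cc(C#CC=O)ccc1OCc1ccccc1
F3 | step 11 | (E)-3-{4-(benzyloxy)-3-[1-(4-(benzyloxy)phenyl)-3-oxo-3-(2,4,6-tris(benzyloxy)phenyl)prop-1-en-2-yl]phenyl}prop-2-ynoic acid | O=C(c1c(OCc2ccccc2)cc(OCc2ccccc2)cc1OCc1ccccc1)/C(=C/c1ccc(OCc2ccccc2)cc1)c1cc(C#CC(=O)O)ccc1OCc1ccccc1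
F4 | step 11 | (E)-2-{2-(benzyloxy)-5-[3-(2-hydroxy-4,6-dimethoxyphenyl)-3-oxoprop-1-yn-1-yl]phenyl}-3-[4-(benzyloxy)phenyl]-1-[2,4,6-tris(benzyloxy)phenyl]prop-2-en-1-one | O=C(c1c(OCc2ccccc2)cc(OCc2ccccc2)cc1OCc1ccccc1)/C(=C/c1ccc(OCc2ccccc2)cc1)c1cc(C#CC(=O)c2c(O)cc(OC)cc2OC)ccc1OCc1ccccc1
F5 | step 11 | 2-{4-(benzyloxy)-3-[(E)-1-(4-(benzyloxy)phenyl)-3-oxo-3-(2,4,6-tris(benzyloxy)phenyl)prop-1-en-2-yl]phenyl}-5,7-dimethoxy-4H-chromen-4-one | O=C(c1c(OCc2ccccc2)cc(OCc2ccccc2)cc1OCc1ccccc1)/C(=C/c1ccc(OCc2ccccc2)cc1)c1cc(-c2cc(=O)c3c(OC)cc(OC)cc3o2)ccc1OCc1ccccc1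
F6 | step 11 | 2-{4-(benzyloxy)-3-[(E)-3-(2,4-bis(benzyloxy)-6-hydroxyphenyl)-1-(4-(benzyloxy)phenyl)-3-oxoprop-1-en-2-yl]phenyl}-5,7-dimethoxy-4H-chromen-4-one | O=C(c1c(O)cc(OCc2ccccc2)cc1OCc1ccccc1)/C(=C/c1ccc(OCc2ccccc2)cc1)c1cc(-c2cc(=O)c3c(OC)cc(OC)cc3o2)ccc1OCc1ccccc1
F7 | step 8 | 1-[2,4-bis(benzyloxy)-6-hydroxyphenyl]-2-[2-(benzyloxy)-5-bromophenyl]ethan-1-one | O=C(Cc1cc(Br)ccc1OCc1ccccc1)c1c(O)cc(OCc2ccccc2)cc1OCc1ccccc1
F8 | step 8 | 1-[2,4-bis(benzyloxy)-6-hydroxyphenyl]-2-[2-(benzyloxy)-5-(3-hydroxyprop-1-yn-1-yl)phenyl]ethan-1-one | O=C(Cc1cc(C#CCO)ccc1OCc1ccccc1)c1c(O)cc(OCc2ccccc2)cc1OCc1ccccc1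
F9 | step 12 | 2-{4-hydroxy-3-[(2S,3R)-5,7-dihydroxy-2-(4-hydroxyphenyl)-4-oxochroman-3-yl]phenyl}-5,7-dimethoxy-4H-chromen-4-one | COc1cc(OC)c2c(=O)cc(-c3ccc(O)c([C@H]4C(=O)c5c(O)cc(O)cc5O[C@@H]4c4ccc(O)cc4)c3)oc2c1
A1 | alternative 1 | pentabenzyl ether of 26 (benzyl at flavone C5 and C4' and at flavanone C5, C7 and C4' oxygens; 2S,3R) | COc1cc(OCc6ccccc6)c2c(=O)cc(-c3ccc(OCc6ccccc6)c([C@H]4C(=O)c5c(OCc6ccccc6)cc(OCc6ccccc6)cc5O[C@@H]4c4ccc(OCc6ccccc6)cc4)c3)oc2c1
A2 | alternative 1 | 5,7-bis(benzyloxy)-4H-chromen-4-one | O=c1ccoc2cc(OCc3ccccc3)cc(OCc3ccccc3)c12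
A3 | alternative 1 | 4-(benzyloxy)phenylzinc chloride | Cl[Zn]c1ccc(OCc2ccccc2)cc1
A4 | alternative 1 | 5-(benzyloxy)-2-[4-(benzyloxy)-3-bromophenyl]-7-methoxy-4H-chromen-4-one | COc1cc(OCc2ccccc2)c2c(=O)cc(-c3ccc(OCc4ccccc4)c(Br)c3)oc2c1
A5 | alternative 1 | (S)-5,7-bis(benzyloxy)-2-[4-(benzyloxy)phenyl]-4-(trimethylsilyloxy)-2H-chromene | C4=C(O[Si](C)(C)C)c5c(OCc6ccccc6)cc(OCc6ccccc6)cc5O[C@@H]4c4ccc(OCc6ccccc6)cc4
A6 | alternative 2 | 2,3-trans-4-methoxyflavan joined at C3 to C3' of 5-(benzyloxy)-7-methoxyflavone, pivalate at the flavone C4' oxygen, benzyl ethers elsewhere (C2 and C3 as in 26, C4 arbitrary) | COc1cc(OCc6ccccc6)c2c(=O)cc(-c3ccc(OC(=O)C(C)(C)C)c([C@H]4[C@@H](OC)c5c(OCc6ccccc6)cc(OCc6ccccc6)cc5O[C@@H]4c4ccc(OCc6ccccc6)cc4)c3)oc2c1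
A7 | alternative 2 | 2,4-bis(benzyloxy)-6-hydroxybenzaldehyde | O=Cc1c(O)cc(OCc2ccccc2)cc1OCc1ccccc1
A8 | alternative 2 | 4-[5-(benzyloxy)-7-methoxy-4-oxo-4H-chromen-2-yl]-2-[(E)-2-(4-(benzyloxy)phenyl)ethenyl]phenyl pivalate | COc1cc(OCc2ccccc2)c2c(=O)cc(-c3ccc(OC(=O)C(C)(C)C)c(/C=C/c4ccc(OCc5ccccc5)cc4)c3)oc2c1
A9 | alternative 2 | O-methyl oxocarbenium of A7 (methoxy ortho-quinone methide cation) | C[O+]=Cc1c(O)cc(OCc2ccccc2)cc1OCc1ccccc1
A10 | alternative 3 | (2S,3R)-trans-flavanone–flavone with 4-(benzyloxy)benzyl ethers at flavanone C5 and C7 oxygens, benzyl at flavanone C4' and flavone C5 oxygens, tert-butyldimethylsilyl at the flavone C4' oxygen | COc1cc(OCc6ccccc6)c2c(=O)cc(-c3ccc(O[Si](C)(C)C(C)(C)C)c([C@H]4C(=O)c5c(OCc6ccc(OCc7ccccc7)cc6)cc(OCc6ccc(OCc7ccccc7)cc6)cc5O[C@@H]4c4ccc(OCc6ccccc6)cc4)c3)oc2c1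
A11 | alternative 3 | 2-diazo-2-{5-[5-(benzyloxy)-7-methoxy-4-oxo-4H-chromen-2-yl]-2-(tert-butyldimethylsilyloxy)phenyl}-1-{2,4,6-tris[(4-(benzyloxy)benzyl)oxy]phenyl}ethan-1-one | COc1cc(OCc2ccccc2)c2c(=O)cc(-c3ccc(O[Si](C)(C)C(C)(C)C)c(C(=[N+]=[N-])C(=O)c4c(OCc5ccc(OCc6ccccc6)cc5)cc(OCc5ccc(OCc6ccccc6)cc5)cc4OCc4ccc(OCc5ccccc5)cc4)c3)oc2c1
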